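## Analysis of the target

The target is a (2S)-flavanone: a chroman-4-one (rings A and C) with a free phenol at C7 and a prenyl (3-methylbut-2-en-1-yl) group at C8, joined through C2 to ring B. Ring B is substituted at C1', C3', C4' and C5': C3' carries a second prenyl group, C4' an oxygen, and C5' a CH2 that closes, through CH2–CMe2 and that oxygen, the 2,2-dimethyldihydropyran ring D. C2 is the only stereocentre. It is benzylic, bears the ring oxygen and lies β to the C4 ketone, so base can erase it by reversible oxa-Michael opening to the chalcone; it is therefore best set late. The two trisubstituted alkenes exclude hydrogenation, strong electrophiles and strong acid, and the C7 phenol next to the C8 prenyl group can close to a further chroman under forcing acid. The main difficulty is ring B: both carbons ortho to the C4' oxygen carry a C5 unit, one cyclised onto the oxygen and one not, so a 3',5'-diprenylphenol would offer two equivalent groups for cyclisation. A second difficulty is the C8 versus C6 placement of the ring A prenyl group. The strategy rests on the C4'–O/C5'–CH2 pair of ring D: these atoms are the ends of an ortho-quinone methide, the CH2–CMe2 unit is isobutene, and the C3' prenyl group is then only a bystander that is already in place.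

## Retrosynthetic reasoning

Target 17 is traced back to its C7 methoxymethyl ether 16. The phenol must be masked because the C–C bond formation before it runs under base, and an acetal can be taken off at the end without touching C2.

In 16 the C2–C1' bond is cut, giving arylboronic acid 10 and chromone 15. This is the most convergent cut: each half is an aromatic compound carrying its own prenyl group, and the forward step, an enantioselective conjugate addition of the aryl group to C2 of the chromone, creates the stereocentre in the last C–C bond formation. A cut through ring C at O1–C2 (chalcone cyclisation) was not chosen because control of C2 in that ring closure is less dependable.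

Boronic acid 10 comes from aryl bromide 7 by exchange of bromine for boron. The bromine only marks C1' and is carried unchanged from the first starting material.

In 7 the O–CMe2 and CH2–CH2 bonds of ring D are cut together. This leads back to ortho-quinone methide 6 and isobutene 5, and 6 arises by dehydration of salicyl alcohol 4. The cut is made here because it is the only one that treats the two ortho substituents of the ring B oxygen differently by construction: the carbon that becomes C4 of ring D is present in 4 as CH2OH, while the other ortho carbon already holds the prenyl group. The forward reaction must form both bonds in one cycloaddition with the gem-dimethyl carbon on oxygen.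

Salicyl alcohol 4 is cut at the aryl–CH2 bond of the prenyl group, giving 5-bromo-2-hydroxybenzyl alcohol 1 and prenyl bromide 2. In 1 the para position is blocked by bromine and one ortho position by CH2OH, so C-alkylation of the phenoxide 3 can only occur at the remaining ortho carbon.

Chromone 15 is opened at O1–C2 to enaminone 14, which comes from acetophenone 13 by one-carbon homologation of the acetyl group. Compound 13 is the mono-protected form of 2,4-dihydroxy-3-prenylacetophenone 12, and 12 is cut at the aryl–prenyl bond to 2,4-dihydroxyacetophenone 11 and prenyl bromide 2. The forward alkylation must go to the carbon between the two oxygens, which becomes C8.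

## Alternatives that were turned down

Alternative 1: Rings A and C are both disconnected, and ring A is grown by an intramolecular Danheiser benzannulation on a chain that already contains C2. Irradiation of diazo enone A1 would give, by Wolff rearrangement, a vinylketene that adds (2+2) to the tethered alkynyl ether (C7–C8 and C4a–C8a, closing ring C). Four-electron ring opening, six-electron closure (C6–C7) and tautomerisation would then give phenol A2, a (2S)-flavan-4-ol silyl ether. In its favour, the ring A pattern is written into the chain: the prenyl group sits on the alkyne carbon that becomes C8, so the C6/C8 question of step 4 does not arise. On this point the alternative is stronger than the chosen route. C2 also enters as a carbinol centre that cannot epimerise. Against it, A1 combines a diazo ketone, an alkynyl ether of a secondary benzylic alcohol (liable to retro-ene loss of a ketene and to sigmatropic shift on mild warming) and two trisubstituted alkenes that can trap the carbene or the ketene. A2 still needs desilylation and oxidation at C4 beside a free phenol. The approach also leaves the ring B problem untouched, so a compound such as 7 would be needed anyway. It is much longer. The chosen strategy offers instead two purchased aromatic rings, a catalytic stereocentre in the last C–C bond formation, and risk confined to one thermal cycloaddition on a small molecule.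

Alternative 2: Ring C is cut at C2–C3 and O1–C8a, with ring A held at the dihydro level. The bis-silyl dienol ether A3 would add to the ring B aldehyde F9 (the compound of the fallback to step 8) under a chiral titanium–binaphthol catalyst, forming C2–C3. Acid would then close O1 onto C8a with loss of silanol to give the dihydroflavanone A4, and dehydrogenation across C5–C6 would lead to 16. In its favour, the stereocentre arises in a well-understood aldehyde addition, no boronic acid is needed, and prenylation of a cyclic 1,3-dione between its carbonyl groups is unambiguous, which is at least as good as step 4 of the chosen route. Against it, the aromatisation of A4 must remove hydrogen from C5 and C6 with an oxidant that spares two prenyl groups, the benzylic CH2 of ring D and the C2–H/C3–H2 pair, whose oxidation would give the flavone and destroy the stereocentre. Telling the two ring oxygens of the dione apart (one acetal, one silyl) costs steps, and A3 is sensitive to hydrolysis. The chosen strategy keeps ring A aromatic throughout and needs no redox change on it.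

Alternative 3: Ring B itself is disconnected across C5'–C6' and C1'–C2'. Diene A5, in which ring D is already present as a dihydropyran, would add to the alkyne of 2-ethynylchromone A6, and a quinone oxidant would dehydrogenate the resulting 1,4-cyclohexadiene to flavone A7. In its favour, ring D exists before ring B does, so the two ortho positions are distinguished as securely as in the chosen route. The regiochemistry is also electronically matched: a 2-oxygenated diene and an acceptor alkyne give the para relation of C4'–O and C1'. Against it, the sequence ends at the flavone oxidation level. C2 would then have to come from an enantioselective 1,4-reduction of a hindered 2-arylchromone in the presence of two trisubstituted alkenes, which excludes hydrogenation, and desilylation would follow. A5 is a skipped triene with an acid-labile enol ether and needs several steps. A6 needs the same C8 prenylation as 15 plus installation of the ethynyl group. The chosen strategy reaches the same differentiation in one step from 4 and sets C2 in a C–C bond-forming event.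

Key step: step 2

Assumption: the antipode of the chiral diene that delivers the aryl group to the Re face of C2 of chromone 15 (giving 2S) is taken to be the (S,S) form, by extension of the facial model for 2-cyclohexenone. This is to be confirmed on a small scale, and the other antipode is used if the sense proves opposite.

Step 1
Reactants: 1 5-bromo-2-hydroxybenzyl alcohol; 2 prenyl bromide (1-bromo-3-methylbut-2-ene)
Product: 4 4-bromo-2-(hydroxymethyl)-6-(3-methylbut-2-en-1-yl)phenol, via sodium phenoxide 3 (not isolated)
Conditions: NaH (1.05 equiv), PhMe, 0 °C to rt; then 2 (1.1 equiv), rt to 45 °C; aq NH4Cl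
Reagents that add atoms: none
Why: Ortho-C-alkylation of a sodium phenoxide held as a tight, aggregated ion pair in a non-polar solvent, where the oxygen is shielded by the cation; one equivalent of base removes only the phenolic proton, and the sole open ortho/para carbon is C6, so tautomerisation of the dienone gives 4.

Step 2
Reactants: 4 4-bromo-2-(hydroxymethyl)-6-(3-methylbut-2-en-1-yl)phenol; 5 isobutene (2-methylpropene)
Product: 7 6-bromo-2,2-dimethyl-8-(3-methylbut-2-en-1-yl)chromane, via ortho-quinone methide 6 (not isolated)
Conditions: 5 (ca. 40 equiv, condensed), PhMe (0.05 M in 4), sealed steel autoclave, 170 °C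
Reagents that add atoms: none
Why: Thermal 1,4-elimination of water from the hydrogen-bonded salicyl alcohol 4 gives the ortho-quinone methide 6, an electron-poor 1-oxadiene (O=C4'–C5'=CH2 in target numbering). Isobutene intercepts 6 in an inverse-electron-demand hetero-Diels–Alder reaction, the closest known reaction type being the thermal chroman synthesis from ortho-hydroxybenzyl alcohols and simple alkenes. Ring D closes as a six-membered ring in one (4+2) event that forms the CH2–CH2 bond and the O–CMe2 bond, asynchronously with the C–C bond in advance, and rearomatisation of ring B drives it. No stereocentre is formed. The step needs regioselectivity (2,2- and not 3,3-dimethyl), which the polarity of the partners secures: the nucleophilic CH2 end of isobutene attacks the electrophilic exocyclic carbon of 6 while positive charge builds at the tertiary carbon that bonds to oxygen. It also needs 6 to take isobutene in preference to the prenyl alkene of a second molecule or to another molecule of 6. The C3' prenyl group cannot add within the same molecule, because its tether starts on the carbonyl side of the oxadiene and the adduct would be a strained bridged ring, but it can add between molecules, and this is countered by the large excess of the less hindered isobutene and by high dilution of 4. The aryl bromide is inert under neutral thermolysis.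

Step 3
Reactants: 7 6-bromo-2,2-dimethyl-8-(3-methylbut-2-en-1-yl)chromane
Product: 10 [2,2-dimethyl-8-(3-methylbut-2-en-1-yl)chroman-6-yl]boronic acid, via aryllithium 8 (not isolated), via lithium triisopropoxyborate 9 (not isolated)
Conditions: n-BuLi (1.1 equiv), THF, −78 °C; B(OiPr)3 (1.5 equiv), −78 °C to rt; 1 M aq HCl, 0 °C
Reagents that add atoms: triisopropyl borate, CC(C)OB(OC(C)C)OC(C)C; water, O
Why: Bromine–lithium exchange at −78 °C is much faster than deprotonation of the benzylic/allylic CH2 groups; the aryllithium is trapped by the borate as the ate complex, and brief cold hydrolysis gives the boronic acid without harm to the prenyl group (lithiation–borylation).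

Step 4
Reactants: 11 2,4-dihydroxyacetophenone; 2 prenyl bromide
Product: 12 1-[2,4-dihydroxy-3-(3-methylbut-2-en-1-yl)phenyl]ethanone
Conditions: 2 (1.0 equiv), 10% aq KOH, 0 °C to rt; then dilute HCl
Reagents that add atoms: none
Why: C-alkylation of a resorcinol-type phenoxide in water, where hydrogen bonding to oxygen favours attack through carbon; C3, flanked by both oxygens, is the most nucleophilic ring carbon, and the C5 and O-alkylated isomers that are expected beside 12 are removed by chromatography.

Step 5
Reactants: 12 1-[2,4-dihydroxy-3-(3-methylbut-2-en-1-yl)phenyl]ethanone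
Product: 13 1-[2-hydroxy-4-(methoxymethoxy)-3-(3-methylbut-2-en-1-yl)phenyl]ethanone
Conditions: MOMCl (1.2 equiv), K2CO3, acetone, 0 °C to rt
Reagents that add atoms: chloromethyl methyl ether, COCCl
Why: Williamson-type O-alkylation; the 2-hydroxyl is tied up in a hydrogen bond to the acetyl oxygen and is far less reactive, so the 4-hydroxyl is protected selectively.

Step 6
Reactants: 13 1-[2-hydroxy-4-(methoxymethoxy)-3-(3-methylbut-2-en-1-yl)phenyl]ethanone
Product: 14 (E)-3-(dimethylamino)-1-[2-hydroxy-4-(methoxymethoxy)-3-(3-methylbut-2-en-1-yl)phenyl]prop-2-en-1-one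
Conditions: Me2NCH(OMe)2 (3 equiv), PhMe, 95 °C
Reagents that add atoms: N,N-dimethylformamide dimethyl acetal, COC(OC)N(C)C
Why: Condensation of the methyl ketone with the amide acetal gives the vinylogous amide (enaminone formation); the chelated phenol, the acetal and the prenyl group are inert to this neutral reagent.

Step 7
Reactants: 14 (E)-3-(dimethylamino)-1-[2-hydroxy-4-(methoxymethoxy)-3-(3-methylbut-2-en-1-yl)phenyl]prop-2-en-1-one
Product: 15 7-(methoxymethoxy)-8-(3-methylbut-2-en-1-yl)-4H-chromen-4-one
Conditions: AcOH (5 equiv), EtOH, 60 °C
Reagents that add atoms: none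
Why: Weak-acid-promoted cyclisation of a 2-hydroxyaryl enaminone: the phenol adds to the β-carbon and dimethylamine is lost (addition–elimination), while the amine acetate buffer is too weakly acidic to cleave the aryl acetal or to add the phenol to the prenyl alkene.

Step 8
Reactants: 10 [2,2-dimethyl-8-(3-methylbut-2-en-1-yl)chroman-6-yl]boronic acid; 15 7-(methoxymethoxy)-8-(3-methylbut-2-en-1-yl)-4H-chromen-4-one
Product: 16 (2S)-2-[2,2-dimethyl-8-(3-methylbut-2-en-1-yl)chroman-6-yl]-7-(methoxymethoxy)-8-(3-methylbut-2-en-1-yl)chroman-4-one
Conditions: 10 (2 equiv), [Rh(C2H4)2Cl]2 (2.5 mol %), (S,S)-2,5-diphenylbicyclo[2.2.2]octa-2,5-diene (6 mol %), aq K3PO4 (0.5 equiv), PhMe/H2O 10:1, 40 °C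
Reagents that add atoms: none
Why: Hayashi–Miyaura asymmetric 1,4-addition of an arylboronic acid to a chromone: transmetalation gives an aryl–rhodium–diene species that inserts the C2=C3 bond with the aryl group delivered to the Re face of C2 as fixed by the C2-symmetric diene, and protonolysis of the rhodium enolate by water releases 16 with C2 as S. The boronic acid has no ortho substituent, and the mild base limits ring opening of the product.

Step 9
Reactants: 16 (2S)-2-[2,2-dimethyl-8-(3-methylbut-2-en-1-yl)chroman-6-yl]-7-(methoxymethoxy)-8-(3-methylbut-2-en-1-yl)chroman-4-one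
Product: 17 (2S)-2-[2,2-dimethyl-8-(3-methylbut-2-en-1-yl)chroman-6-yl]-7-hydroxy-8-(3-methylbut-2-en-1-yl)chroman-4-one
Conditions: 3 M aq HCl, MeOH, rt
Reagents that add atoms: none
Why: Acid-catalysed transacetalisation of the aryl methoxymethyl ether to methanol (acetal cleavage) is fast at room temperature, whereas protonation of the trisubstituted alkenes and opening of ring C need much stronger conditions, so both prenyl groups, ring D and the C2 configuration are kept.

Compound list

1 | 5-bromo-2-hydroxybenzyl alcohol | OCc1cc(Br)ccc1O | starting material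
2 | prenyl bromide (1-bromo-3-methylbut-2-ene) | CC(C)=CCBr | starting material
3 | sodium 4-bromo-2-(hydroxymethyl)phenolate | [Na+].[O-]c1ccc(Br)cc1CO | intermediate (not isolated)
4 | 4-bromo-2-(hydroxymethyl)-6-(3-methylbut-2-en-1-yl)phenol | OCc1cc(Br)cc(CC=C(C)C)c1O | intermediate
5 | isobutene (2-methylpropene) | C=C(C)C | starting material
6 | 4-bromo-6-methylidene-2-(3-methylbut-2-en-1-yl)cyclohexa-2,4-dien-1-one | C=C1C=C(Br)C=C(CC=C(C)C)C1=O | intermediate (not isolated)
7 | 6-bromo-2,2-dimethyl-8-(3-methylbut-2-en-1-yl)chromane | Brc1cc(CC=C(C)C)c2OC(C)(C)CCc2c1 | intermediate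
8 | [2,2-dimethyl-8-(3-methylbut-2-en-1-yl)chroman-6-yl]lithium | [Li]c1cc(CC=C(C)C)c2OC(C)(C)CCc2c1 | intermediate (not isolated)
9 | lithium [2,2-dimethyl-8-(3-methylbut-2-en-1-yl)chroman-6-yl]triisopropoxyborate | [Li+].CC(C)O[B-](OC(C)C)(OC(C)C)c1cc(CC=C(C)C)c2OC(C)(C)CCc2c1 | intermediate (not isolated)
10 | [2,2-dimethyl-8-(3-methylbut-2-en-1-yl)chroman-6-yl]boronic acid | OB(O)c1cc(CC=C(C)C)c2OC(C)(C)CCc2c1 | intermediate
11 | 2,4-dihydroxyacetophenone | CC(=O)c1ccc(O)cc1O | starting material
12 | 1-[2,4-dihydroxy-3-(3-methylbut-2-en-1-yl)phenyl]ethanone | CC(=O)c1ccc(O)c(CC=C(C)C)c1O | intermediate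
13 | 1-[2-hydroxy-4-(methoxymethoxy)-3-(3-methylbut-2-en-1-yl)phenyl]ethanone | CC(=O)c1ccc(OCOC)c(CC=C(C)C)c1O | intermediate
14 | (E)-3-(dimethylamino)-1-[2-hydroxy-4-(methoxymethoxy)-3-(3-methylbut-2-en-1-yl)phenyl]prop-2-en-1-one | CN(C)/C=C/C(=O)c1ccc(OCOC)c(CC=C(C)C)c1O | intermediate
15 | 7-(methoxymethoxy)-8-(3-methylbut-2-en-1-yl)-4H-chromen-4-one | O=c1ccoc2c1ccc(OCOC)c2CC=C(C)C | intermediate
16 | (2S)-2-[2,2-dimethyl-8-(3-methylbut-2-en-1-yl)chroman-6-yl]-7-(methoxymethoxy)-8-(3-methylbut-2-en-1-yl)chroman-4-one | CC(C)=CCc1cc([C@@H]2CC(=O)c3ccc(OCOC)c(CC=C(C)C)c3O2)cc2c1OC(C)(C)CC2 | intermediate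
17 | (2S)-2-[2,2-dimethyl-8-(3-methylbut-2-en-1-yl)chroman-6-yl]-7-hydroxy-8-(3-methylbut-2-en-1-yl)chroman-4-one | CC(C)=CCc1cc([C@@H]2CC(=O)c3ccc(O)c(CC=C(C)C)c3O2)cc2c1OC(C)(C)CC2 | target

Total step count: 9. Longest linear sequence: 6 steps (11 to 17, steps 4 to 9); the ring B branch is 5 steps (steps 1 to 3, then 8 and 9).

Least certain steps

Step 2 (key step). The quinone methide may be consumed by oligomerisation, that is by cycloaddition with a second quinone methide or with the prenyl alkene of another molecule. Isobutene is only a moderately reactive partner, and the temperature needed for dehydration is high enough that the ortho-prenylphenol may also begin to cyclise. Fallback, from 1 back to 7: the cycloaddition is run before the prenyl group is present. Heating 1 with isobutene 5 under the conditions of step 2 should give, through 4-bromo-6-methylidenecyclohexa-2,4-dien-1-one F1, 6-bromo-2,2-dimethylchromane F2. Iodination (N-iodosuccinimide, cat. CF3CO2H, MeCN) at C8, the only free position ortho or para to the ring oxygen, gives 6-bromo-8-iodo-2,2-dimethylchromane F3. Iodine–magnesium exchange (iPrMgCl·LiCl, THF, −20 °C), which leaves the bromide alone, gives (6-bromo-2,2-dimethylchroman-8-yl)magnesium chloride F4. Coupling of F4 with prenyl bromide 2 (CuBr·SMe2 cat.) returns to 7.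

Step 1. O-alkylation may compete with C-alkylation, and conversion of the heterogeneous phenoxide may be incomplete, because the ion pairing that steers the electrophile to carbon is easily disturbed. Fallback, from 1 back to 4: the prenyl group is built from an allyl group placed by sigmatropic rearrangement. O-allylation of 1 (allyl bromide, K2CO3, acetone) gives [2-(allyloxy)-5-bromophenyl]methanol F5, and oxidation with MnO2 gives 2-(allyloxy)-5-bromobenzaldehyde F6. The aldehyde level is used because a salicyl alcohol would shed water at the temperature of the next operation. Aromatic Claisen rearrangement (N,N-diethylaniline, 190 °C) to the only free ortho carbon gives 3-allyl-5-bromo-2-hydroxybenzaldehyde F7. Cross-metathesis with 2-methylbut-2-ene (second-generation Grubbs catalyst, RuCl2(=CHPh)(H2IMes)(PCy3), CH2Cl2, 40 °C) gives 5-bromo-2-hydroxy-3-(3-methylbut-2-en-1-yl)benzaldehyde F8, and NaBH4 in MeOH reduces F8 to 4.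

Step 8. Protodeboronation of the electron-rich boronic acid may outrun insertion into the donor-substituted chromone, and enantiopurity may be partly lost through base-mediated opening and re-closure of ring C. Fallback, from 7 back to 16: a racemic chalcone route followed by resolution. Aryllithium 8, made from 7 as in step 3, is quenched with DMF and then dilute HCl to give 2,2-dimethyl-8-(3-methylbut-2-en-1-yl)chromane-6-carbaldehyde F9. Claisen–Schmidt condensation of F9 with 13 (KOH, EtOH, rt) gives (E)-3-[2,2-dimethyl-8-(3-methylbut-2-en-1-yl)chroman-6-yl]-1-[2-hydroxy-4-(methoxymethoxy)-3-(3-methylbut-2-en-1-yl)phenyl]prop-2-en-1-one F10. Oxa-Michael closure (NaOAc, EtOH, reflux) gives racemic 2-[2,2-dimethyl-8-(3-methylbut-2-en-1-yl)chroman-6-yl]-7-(methoxymethoxy)-8-(3-methylbut-2-en-1-yl)chroman-4-one F11. Preparative chromatography on a chiral stationary phase separates 16 from its (2R) enantiomer F12, and F12 is returned to the NaOAc equilibration.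

Step 9. The freed C7 phenol may add to the C8 prenyl alkene under acid, or the alkenes may be hydrated, because the deprotection and these side reactions all begin with protonation. Fallback, from 12 to 17: the phenol is carried as an allyl ether and freed without acid. Allylation of 12 (allyl bromide, K2CO3, acetone) gives 1-[2-hydroxy-3-(3-methylbut-2-en-1-yl)-4-(prop-2-en-1-yloxy)phenyl]ethanone F13. The conditions of step 6 give (E)-3-(dimethylamino)-1-[2-hydroxy-3-(3-methylbut-2-en-1-yl)-4-(prop-2-en-1-yloxy)phenyl]prop-2-en-1-one F14, and those of step 7 give 8-(3-methylbut-2-en-1-yl)-7-(prop-2-en-1-yloxy)-4H-chromen-4-one F15. Addition of 10 as in step 8 gives (2S)-2-[2,2-dimethyl-8-(3-methylbut-2-en-1-yl)chroman-6-yl]-8-(3-methylbut-2-en-1-yl)-7-(prop-2-en-1-yloxy)chroman-4-one F16. Deallylation with zerovalent palladium (Pd(PPh3)4 cat., morpholine, THF, rt) gives 17.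

Step 4. Site selectivity of the phenoxide alkylation may be poor (C3 against C5 and oxygen), since all three sites of the resorcinol anion are nucleophilic. Fallback, from 11 back to 12: the prenyl group is delivered intramolecularly. Etherification of the 4-hydroxyl of 11 (3-chloro-3-methylbut-1-yne, K2CO3, KI, CuI cat., acetone) gives 1-[2-hydroxy-4-(2-methylbut-3-yn-2-yloxy)phenyl]ethanone F17. Semi-hydrogenation (H2, Lindlar catalyst Pd/CaCO3 poisoned with Pb(OAc)2, quinoline) gives 1-[2-hydroxy-4-(2-methylbut-3-en-2-yloxy)phenyl]ethanone F18. Aromatic Claisen rearrangement of F18 (N,N-diethylaniline, 150 °C) goes to C3, the ortho carbon favoured by the bond fixation of the chelated acetyl phenol, and gives 12.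

Further compounds

F1 | step 2 | 4-bromo-6-methylidenecyclohexa-2,4-dien-1-one | C=C1C=C(Br)C=CC1=O
F2 | step 2 | 6-bromo-2,2-dimethylchromane | Brc1ccc2OC(C)(C)CCc2c1
F3 | step 2 | 6-bromo-8-iodo-2,2-dimethylchromane | Ic1cc(Br)cc2CCC(C)(C)Oc12
F4 | step 2 | (6-bromo-2,2-dimethylchroman-8-yl)magnesium chloride | Cl[Mg]c1cc(Br)cc2CCC(C)(C)Oc12
F5 | step 1 | [2-(allyloxy)-5-bromophenyl]methanol | OCc1cc(Br)ccc1OCC=C
F6 | step 1 | 2-(allyloxy)-5-bromobenzaldehyde | O=Cc1cc(Br)ccc1OCC=C
F7 | step 1 | 3-allyl-5-bromo-2-hydroxybenzaldehyde | O=Cc1cc(Br)cc(CC=C)c1O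
F8 | step 1 | 5-bromo-2-hydroxy-3-(3-methylbut-2-en-1-yl)benzaldehyde | O=Cc1cc(Br)cc(CC=C(C)C)c1O
F9 | step 8 | 2,2-dimethyl-8-(3-methylbut-2-en-1-yl)chromane-6-carbaldehyde | O=Cc1cc(CC=C(C)C)c2OC(C)(C)CCc2c1
F10 | step 8 | (E)-3-[2,2-dimethyl-8-(3-methylbut-2-en-1-yl)chroman-6-yl]-1-[2-hydroxy-4-(methoxymethoxy)-3-(3-methylbut-2-en-1-yl)phenyl]prop-2-en-1-one | CC(C)=CCc1c(OCOC)ccc(C(=O)/C=C/c2cc(CC=C(C)C)c3OC(C)(C)CCc3c2)c1O
F11 | step 8 | racemic 2-[2,2-dimethyl-8-(3-methylbut-2-en-1-yl)chroman-6-yl]-7-(methoxymethoxy)-8-(3-methylbut-2-en-1-yl)chroman-4-one | CC(C)=CCc1cc(C2CC(=O)c3ccc(OCOC)c(CC=C(C)C)c3O2)cc2c1OC(C)(C)CC2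
F12 | step 8 | (2R)-2-[2,2-dimethyl-8-(3-methylbut-2-en-1-yl)chroman-6-yl]-7-(methoxymethoxy)-8-(3-methylbut-2-en-1-yl)chroman-4-one | CC(C)=CCc1cc([C@H]2CC(=O)c3ccc(OCOC)c(CC=C(C)C)c3O2)cc2c1OC(C)(C)CC2
F13 | step 9 | 1-[2-hydroxy-3-(3-methylbut-2-en-1-yl)-4-(prop-2-en-1-yloxy)phenyl]ethanone | CC(=O)c1ccc(OCC=C)c(CC=C(C)C)c1O
F14 | step 9 | (E)-3-(dimethylamino)-1-[2-hydroxy-3-(3-methylbut-2-en-1-yl)-4-(prop-2-en-1-yloxy)phenyl]prop-2-en-1-one | CN(C)/C=C/C(=O)c1ccc(OCC=C)c(CC=C(C)C)c1O
F15 | step 9 | 8-(3-methylbut-2-en-1-yl)-7-(prop-2-en-1-yloxy)-4H-chromen-4-one | O=c1ccoc2c1ccc(OCC=C)c2CC=C(C)C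
F16 | step 9 | (2S)-2-[2,2-dimethyl-8-(3-methylbut-2-en-1-yl)chroman-6-yl]-8-(3-methylbut-2-en-1-yl)-7-(prop-2-en-1-yloxy)chroman-4-one | CC(C)=CCc1cc([C@@H]2CC(=O)c3ccc(OCC=C)c(CC=C(C)C)c3O2)cc2c1OC(C)(C)CC2
F17 | step 4 | 1-[2-hydroxy-4-(2-methylbut-3-yn-2-yloxy)phenyl]ethanone | CC(=O)c1ccc(OC(C)(C)C#C)cc1O
F18 | step 4 | 1-[2-hydroxy-4-(2-methylbut-3-en-2-yloxy)phenyl]ethanone | CC(=O)c1ccc(OC(C)(C)C=C)cc1O
A1 | alternative 1 | (7S)-5-[(tert-butyldimethylsilyl)oxy]-4-diazo-7-[2,2-dimethyl-8-(3-methylbut-2-en-1-yl)chroman-6-yl]-7-[(5-methylhex-4-en-1-yn-1-yl)oxy]hept-1-en-3-one | C=CC(=O)C(=[N+]=[N-])C(O[Si](C)(C)C(C)(C)C)C[C@@H](c1cc(CC=C(C)C)c2OC(C)(C)CCc2c1)OC#CCC=C(C)C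
A2 | alternative 1 | (2S)-4-[(tert-butyldimethylsilyl)oxy]-2-[2,2-dimethyl-8-(3-methylbut-2-en-1-yl)chroman-6-yl]-8-(3-methylbut-2-en-1-yl)chroman-7-ol, C4 configuration open | CC(C)(C)[Si](C)(C)OC1C[C@@H](c3cc(CC=C(C)C)c4OC(C)(C)CCc4c3)Oc2c1ccc(O)c2CC=C(C)C
A3 | alternative 2 | 4-(methoxymethoxy)-3-(3-methylbut-2-en-1-yl)-2-(trimethylsilyloxy)-1-[1-(trimethylsilyloxy)ethenyl]cyclohexa-1,3-diene | C=C(O[Si](C)(C)C)C1=C(O[Si](C)(C)C)C(CC=C(C)C)=C(OCOC)CC1
A4 | alternative 2 | (2S)-2-[2,2-dimethyl-8-(3-methylbut-2-en-1-yl)chroman-6-yl]-7-(methoxymethoxy)-8-(3-methylbut-2-en-1-yl)-2,3,5,6-tetrahydro-4H-chromen-4-one | O=C1C[C@@H](c3cc(CC=C(C)C)c4OC(C)(C)CCc4c3)OC2=C1CCC(OCOC)=C2CC=C(C)C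
A5 | alternative 3 | 2,2-dimethyl-6-(5-methylhexa-1,4-dien-2-yl)-3,4-dihydro-2H-pyran | C=C(CC=C(C)C)C1=CCCC(C)(C)O1
A6 | alternative 3 | 7-[(tert-butyldimethylsilyl)oxy]-2-ethynyl-8-(3-methylbut-2-en-1-yl)-4H-chromen-4-one | C#Cc1cc(=O)c2ccc(O[Si](C)(C)C(C)(C)C)c(CC=C(C)C)c2o1
A7 | alternative 3 | 7-[(tert-butyldimethylsilyl)oxy]-2-[2,2-dimethyl-8-(3-methylbut-2-en-1-yl)chroman-6-yl]-8-(3-methylbut-2-en-1-yl)-4H-chromen-4-one | O=c1cc(-c3cc(CC=C(C)C)c4OC(C)(C)CCc4c3)oc2c1ccc(O[Si](C)(C)C(C)(C)C)c2CC=C(C)C
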